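# Proposed total synthesis of CNP0395728.1

## Structural features

The target is a 2,3,4-trisubstituted oxolane in which C2 carries an aryl group (ring B), C3 a hydroxymethyl group and C4 a 4-hydroxy-3-methoxybenzyl group (ring A), all on one face, (2R,3R,4R), so that the C2 aryl group is cis to its neighbour, the less stable arrangement. Ring B is also the benzo ring of a trans-2-aryl-3-hydroxymethyl-7-methoxy-2,3-dihydrobenzofuran, (2R,3S), joined to the oxolane through C5, and its 2-aryl group, ring C, is the benzo ring of a second unit of the same kind, (2S,3R), which ends in the guaiacyl ring D. The seven stereocentres therefore fall into three clusters (three contiguous centres on the oxolane, two adjacent pairs on the furans) that are separated by arenes and cannot control one another, and the two furan units have opposite absolute sense. The fragile bonds are the three benzylic ether C–O bonds (oxolane C2–O1 and both furan C2–O1), each para to a ring oxygen: acid ionises them and lets C2 drift to the thermodynamic side, which for the oxolane is the wrong one. The two free phenols are oxidisable and, under base, can open these ethers through quinone methides. The real difficulty is the kinetic creation and preservation of the all-cis oxolane. The feature used is the oxolane C2–C3 bond: C2 is a benzylic ether carbon whose hydrogen is activated by O1 and by the para oxygen of ring B, and C3, with its one-carbon substituent and that of C4, can be folded into a γ-lactone fused across C3–C4. The single centre C4 then dictates C3 through the ring fusion and C2 through the geometry of ring closure.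

## Logic of the disconnections

45 ⇒ 44 ⇒ 42. Four Si–O bonds are cut and the C3 hydroxymethyl carbon is raised to the amide level. No skeletal bond changes. The gain is that the phenols and primary alcohols travel as fluoride-labile ethers and the C3 carbon keeps a handle that tells it apart from the C4 carbon. The forward steps must avoid acid and must not let an all-cis C3 aldehyde linger.

42 ⇒ 40 + 41. The C(sp3)–C(aryl) bond between the methylene on C4 and ring A is cut. Ring A is a simple arene best added last, and the cut turns the C4 substituent into a one-carbon unit at the oxidation level of a lactone CH2–O. The forward step must join a primary alkyl bromide to an electron-rich aryl bromide without a reagent that attacks the amide.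

40 ⇒ 39 ⇒ 38. The C–Br bond is traced back to C–O and the acyl–O bond is re-formed, which ties the one-carbon arms on C3 and C4 into a cis-fused γ-lactone. The gain is that the two arms are distinguished by oxidation level inside a ring. The forward steps must open the lactone with an amine that stops at the amide and must activate the freed alcohol next to that amide.

38 ⇒ 37. The oxolane C2–C3 bond is cut. This removes one ring and two stereocentres and leaves C4 as the only centre of the fragment. The forward step must form the bond by insertion of a lactone α-carbenoid into one particular benzylic hydrogen, with cis fusion and with the aryl group on the concave face.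

37 ⇒ 35 ⇒ 27 + 34. The diazo carbon is traced back to a methylene group, then the benzylic C–O ether bond is cut. The molecule falls into the large aryl part and a five-carbon chiral lactone. The forward steps must make the ether without base, because 34 can lose its configuration by acyl migration between its two hydroxymethyl arms, and must activate the weakly acidic lactone for diazo transfer.

34 ⇒ 33 ⇒ 32 ⇒ 30 ⇒ 28. The hydroxymethyl group is traced to a carboxyl group, the single enantiomer to a resolved racemate, and the lactone C–O bond to an intramolecular displacement after conjugate addition to an unsaturated diacid. The forward steps must reduce an acid in the presence of a lactone.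

27 ⇒ 26 ⇒ 24 ⇒ 23. The imidate C–O bond, the benzylic C–C bond to ring B (from C–Br) and one Si–O bond are cut. The bromine serves as a latent hydroxymethyl group that survives everything before it.

23 ⇒ 20 ⇒ 11 + 19. The outer furan O1–C2 bond and then the C2–C3 bond are cut (aldol). The auxiliary sets C3 and C2 follows in the ring closure. The forward steps must keep C3 intact while the benzylic carbon is ionised and must spare the silyl ethers.

19 ⇒ 18 ⇒ 17 ⇒ 14 ⇒ 9 + 13. The same two cuts are made on the inner furan with the enantiomeric auxiliary. The aryl bromide of 18 is the latent aldehyde that links the two rounds.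

9 and 11 ⇒ 7 + 8 or 10; 7 ⇒ 6 ⇒ 4 ⇒ 3 ⇒ 2 ⇒ 1; 13 ⇒ 12; 41 ⇒ 1. The imide N–C bonds are cut, and both imides fall back on a single acyl fluoride, whose C–F bond is traced to the C–OH bond of the acid. One activated batch then serves both antipodal auxiliaries, and the activation must spare the aryl acetal. The acetic acid side chain is traced to an allyl group placed ortho to the phenol by a sigmatropic shift, and the allyl group to an O-allyl ether of 1. The remaining cuts are O–Si bonds.

## Other disconnections considered

Alternative 1: The cut is at the two C3–C3a bonds of the dihydrobenzofurans. Each five-membered ring is traced back, by a retro ring contraction, to a chroman-4-one, so that diester A2 comes from bis-flavanone A1, whose two ketone carbons become the ester carbons. In the forward direction PhI(OAc)2 (trivalent iodine) with H2SO4 in trimethyl orthoformate would turn each ketone into its enol ether, iodinate C3 and trigger a 1,2-shift of the fused arene carbon from C4 to C3 with departure of the iodine group.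
- In its favour: two rings, two C–C bonds and both C3 centres arise in one operation from the C2 centres; the ester level leads straight to the hydroxymethyl groups; the bromine of A2 is the same handle as in 24.
- Against it here: both 2-aryl groups are electron-rich, so migration of the C2 aryl group and plain dehydrogenation of the heterocycle should compete, twice in one molecule. The medium is strongly acidic, and a flavanone can open and re-close there and lose its C2 configuration. The two C2 centres of A1 must be set in opposite absolute sense, for which no method as dependable as an auxiliary aldol is at hand.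
- Comparison, structure: A2 maps onto 23 and would stand in for the sequence that ends there (steps 5 to 14), but it leaves the oxolane untouched, so the chosen key step or an equivalent would still be needed.
- Comparison, mechanism: a stereospecific shift sets C3 from C2, whereas the chosen route sets C3 by the auxiliary and lets C2 follow. Each leans on one centre to place the other, and neither is clearly superior.
- Comparison, step economy: the alternative is the better, since both rings form in one step. On stereochemical reliability the chosen plan is the better.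

Alternative 2: The cut is at C2–C3 and O1–C2 of one dihydrobenzofuran, a [4+1] disconnection to sulfone A3 and sulfonium salt A5. In the forward direction base would expel the sulfinate group from A3 to give the ortho-quinone methide A4. A5, deprotonated at its benzylic carbon, would add to the exocyclic carbon of A4, and the phenoxide would then displace the sulfur substituent to give bromide A6.
- In its favour: two bonds, the ring and both stereocentres form in one convergent step. The conditions are basic, so no benzylic cation is involved; on this point the alternative is the better of the two, because the chosen route closes its furans through a cation. A6 differs from 18 only in one silyl group, so everything after it would be equal.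
- Against it here: A4 carries a CH2O substituent with α-hydrogens on its exocyclic carbon and could be lost by tautomerisation before it is trapped. Absolute and trans control would rest on a chiral sulfur group steering a semi-stabilised ylide, which is less secure than an auxiliary aldol. For the second round ring C would have to be turned from aryl bromide into a benzylic sulfonium salt, several steps.
- Comparison, structure: it builds the same furan units and leaves the oxolane to another method.
- Comparison, mechanism: ylide addition and SN2 closure against aldol addition and SN1 closure.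
- Comparison, step economy: about equal, since each partner needs three to four steps. The need for both antipodes of a chiral controller is equal in the two plans.

Alternative 3: The cut is at both O1–C7a bonds, leading to the acyclic diiodo diol A7, in which all four furan stereocentres are already in place. In the forward direction CuI with 1,10-phenanthroline and Cs2CO3 would couple each secondary benzylic alkoxide with the neighbouring aryl iodide, with retention at the carbinol carbons, to give acetal A8.
- In its favour: the closure is stereospecific and has no cationic or elimination path, so on the integrity of C2 and C3 it is the better of the two. Both rings close in one operation. It rests on the same syn-aldol logic as the chosen route, so the stereochemical source is equal.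
- Against it here: each iodide is flanked by a methoxy group and a branched chain, which should slow the copper step. Hot carbonate acts on hindered secondary benzylic alkoxides. The iodides rule out the halogen–lithium exchange that links the two aldol rounds here, so the ring C aldehyde function would have to be carried masked, and the first carbinol would need protection through the second aldol.
- Comparison, structure: it gives the same bis(dihydrobenzofuran) at the aldehyde level of ring B and is silent on the oxolane.
- Comparison, mechanism: copper-mediated C–O coupling with retention against acid-mediated closure under thermodynamic control.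
- Comparison, step economy: roughly equal, since the saved closures are offset by extra protection and by a separate iodinated building block.

Key step: step 24

## Remarks before the steps

- Abbreviations used in names:
  - ArM = 5-bromo-3-methoxy-2-(methoxymethoxy)phenyl.
  - ArD = 3-methoxy-4-(triisopropylsilyloxy)phenyl.
  - In* = (2S,3R)-3-[(tert-butyldiphenylsilyl)oxymethyl]-7-methoxy-2-ArD-2,3-dihydro-1-benzofuran-5-yl.
  - Ar* = (2R,3S)-3-[(tert-butyldiphenylsilyl)oxymethyl]-7-methoxy-2-In*-2,3-dihydro-1-benzofuran-5-yl.
- Protecting groups: the primary alcohols are carried as TBDPS ethers and the phenols as TIPS ethers, because the former must survive aqueous acid (step 14) and the latter organolithium, amide base and hydride reagents.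
- Configuration check: the configurations of 37, 38 and 45 are mutually consistent. C4 of 37 is R and becomes C4 of 45, and the endo aryl group of 38 is the all-cis oxolane.
- Resolution: the route is written for the enantiomer of 1-phenylethylamine with which the (S)-enantiomer of 30 forms the less soluble salt.

## Route

Step 1
Reactants: 1 4-bromo-2-methoxyphenol
Product: 2 1-(allyloxy)-4-bromo-2-methoxybenzene
Conditions: allyl bromide, K2CO3, acetone, reflux
Reagents that add atoms: allyl bromide, C=CCBr
Why: Williamson O-alkylation of the phenoxide; no stereocentre is involved.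

Step 2
Reactants: 2 1-(allyloxy)-4-bromo-2-methoxybenzene
Product: 3 2-allyl-4-bromo-6-methoxyphenol
Conditions: PhNEt2, 190 °C
Reagents that add atoms: none
Why: Aromatic Claisen rearrangement ([3,3] shift, then tautomerisation); the methoxy group blocks one ortho position and bromine the para position, so the allyl group can only arrive at C6.

Step 3
Reactants: 3 2-allyl-4-bromo-6-methoxyphenol
Product: 4 1-allyl-5-bromo-3-methoxy-2-(methoxymethoxy)benzene
Conditions: MeOCH2Cl, i-Pr2NEt, CH2Cl2, 0 °C → rt
Reagents that add atoms: chloromethyl methyl ether, COCCl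
Why: Acetal protection of the phenol; the MOM ether withstands base, boron enolate and hydride chemistry and is released later by the same acid that closes the furan ring.

Step 4
Reactants: 4 1-allyl-5-bromo-3-methoxy-2-(methoxymethoxy)benzene
Product: 6 2-[5-bromo-3-methoxy-2-(methoxymethoxy)phenyl]acetic acid, via aldehyde 5 (not isolated)
Conditions: O3, MeCN–H2O (9:1), 0 °C; then NaClO2, NaH2PO4, 0 °C → rt
Reagents that add atoms: ozone, [O-][O+]=O; sodium chlorite, [Na+].[O-]Cl=O
Why: Ozonolysis in wet acetonitrile, where water intercepts the carbonyl oxide and gives the aldehyde without a reductive work-up, then Pinnick oxidation in the same flask; the hydrogen peroxide from the first stage scavenges hypochlorite and protects the electron-rich ring, and the terminal alkene reacts with ozone far faster than the bromoarene.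

Step 5
Reactants: 6 2-[5-bromo-3-methoxy-2-(methoxymethoxy)phenyl]acetic acid
Product: 7 2-[5-bromo-3-methoxy-2-(methoxymethoxy)phenyl]acetyl fluoride
Conditions: cyanuric fluoride, pyridine, CH2Cl2, −10 °C → rt
Reagents that add atoms: cyanuric fluoride (2,4,6-trifluoro-1,3,5-triazine), Fc1nc(F)nc(F)n1
Why: Deoxyfluorination of the carboxylic acid: the pyridinium carboxylate displaces fluoride from the triazine and the released fluoride attacks the acyloxytriazine at the acyl carbon. The pyridine-buffered medium leaves the MOM acetal alone, and the acyl fluoride tolerates aqueous work-up and brief storage, so one batch can be divided between the two auxiliaries.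

Step 6
Reactants: 7 2-[5-bromo-3-methoxy-2-(methoxymethoxy)phenyl]acetyl fluoride; 8 (S)-4-benzyl-1,3-oxazolidin-2-one
Product: 9 (4S)-4-benzyl-3-[2-(ArM)acetyl]-1,3-oxazolidin-2-one
Conditions: i-Pr2NEt, CH2Cl2, rt
Reagents that add atoms: none
Why: N-Acylation of the oxazolidinone by the acyl fluoride under a mild amine base; no organolithium reagent meets the aryl bromide or the acidic arylacetyl hydrogens.

Step 7
Reactants: 7 2-[5-bromo-3-methoxy-2-(methoxymethoxy)phenyl]acetyl fluoride; 10 (R)-4-benzyl-1,3-oxazolidin-2-one
Product: 11 (4R)-4-benzyl-3-[2-(ArM)acetyl]-1,3-oxazolidin-2-one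
Conditions: i-Pr2NEt, CH2Cl2, rt
Reagents that add atoms: none
Why: Same N-acylation with the enantiomeric auxiliary on the second portion of 7, needed because the two furan units have opposite absolute sense.

Step 8
Reactants: 12 vanillin
Product: 13 3-methoxy-4-(triisopropylsilyloxy)benzaldehyde
Conditions: i-Pr3SiCl, imidazole, DMF, rt
Reagents that add atoms: chlorotriisopropylsilane, CC(C)[Si](Cl)(C(C)C)C(C)C
Why: Silylation of the phenol; the aryl TIPS ether is chosen for its resistance to the later acid, organolithium and hydride steps.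

Step 9
Reactants: 9 (4S)-imide; 13 3-methoxy-4-(triisopropylsilyloxy)benzaldehyde
Product: 14 (4S)-4-benzyl-3-[(2S,3S)-2-(ArM)-3-hydroxy-3-(ArD)propanoyl]-1,3-oxazolidin-2-one
Conditions: Bu2BOTf, i-Pr2NEt, CH2Cl2, −78 → 0 °C; 13, −78 → 0 °C; pH 7 buffer, MeOH, 30% H2O2
Reagents that add atoms: none
Why: Evans syn-aldol reaction through the (Z)-boron enolate and a chair transition state in which the benzyl group of the auxiliary shields one enolate face; this fixes the α-carbon as S, which becomes C3 (R) of the inner furan, while the syn carbinol centre is lost later.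

Step 10
Reactants: 14 inner aldol adduct
Product: 17 [(2S,3R)-5-bromo-7-methoxy-2-(ArD)-2,3-dihydro-1-benzofuran-3-yl]methanol, via diol 15 (not isolated), via phenol triol 16 (not isolated)
Conditions: LiBH4, MeOH (1 equiv), THF, 0 °C; then 2 M aq. HCl, 35 °C
Reagents that add atoms: none
Why: Reductive cleavage of the imide gives the 1,3-diol and frees the auxiliary; the acid then removes the MOM group and ionises the para-silyloxybenzylic alcohol, and the ortho phenol captures the cation in a 5-exo closure that gives the 2,3-trans ring (C2 = S) under thermodynamic control, while C3 keeps the configuration set in step 9 and the primary alcohol cannot compete because it would close a four-membered ring.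

Step 11
Reactants: 17 inner furan alcohol
Product: 18 [(2S,3R)-5-bromo-7-methoxy-2-(ArD)-2,3-dihydro-1-benzofuran-3-yl]methyl tert-butyldiphenylsilyl ether
Conditions: t-BuPh2SiCl, imidazole, DMF, rt
Reagents that add atoms: tert-butyl(chloro)diphenylsilane, CC(C)(C)[Si](Cl)(c1ccccc1)c1ccccc1
Why: Silylation of the primary alcohol; TBDPS is used because this ether must survive the aqueous acid of step 14.

Step 12
Reactants: 18 inner furan bromide
Product: 19 (2S,3R)-3-[(tert-butyldiphenylsilyl)oxymethyl]-7-methoxy-2-(ArD)-2,3-dihydro-1-benzofuran-5-carbaldehyde (In*–CHO)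
Conditions: n-BuLi, THF, −78 °C; DMF, −78 → 0 °C
Reagents that add atoms: N,N-dimethylformamide, CN(C)C=O
Why: Bromine–lithium exchange, fast at −78 °C, followed by Bouveault formylation with DMF; the silyl ethers and the benzylic ether are inert at this temperature.

Step 13
Reactants: 11 (4R)-imide; 19 In*–CHO
Product: 20 (4R)-4-benzyl-3-[(2R,3R)-2-(ArM)-3-hydroxy-3-(In*)propanoyl]-1,3-oxazolidin-2-one
Conditions: Bu2BOTf, i-Pr2NEt, CH2Cl2, −78 → 0 °C; 19, −78 → 0 °C; pH 7 buffer, MeOH, 30% H2O2
Reagents that add atoms: none
Why: Second Evans syn-aldol reaction under reagent control; the (R)-auxiliary fixes the α-carbon as R, which becomes C3 (S) of the outer furan, and the remote centres of 19 have no say.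

Step 14
Reactants: 20 outer aldol adduct
Product: 23 [(2R,3S)-5-bromo-7-methoxy-2-(In*)-2,3-dihydro-1-benzofuran-3-yl]methanol, via diol 21 (not isolated), via phenol triol 22 (not isolated)
Conditions: LiBH4, MeOH (1 equiv), THF, 0 °C; then 2 M aq. HCl, 35 °C
Reagents that add atoms: none
Why: Same reductive cleavage and acid-mediated closure as in step 10; the cation is now stabilised by the ring oxygen of the inner furan para to it, trans closure sets the outer C2 as R, and the TBDPS and aryl TIPS ethers resist the dilute acid.

Step 15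
Reactants: 23 bis(dihydrobenzofuran) alcohol
Product: 24 Ar*–Br
Conditions: t-BuPh2SiCl, imidazole, DMF, rt
Reagents that add atoms: tert-butyl(chloro)diphenylsilane, CC(C)(C)[Si](Cl)(c1ccccc1)c1ccccc1
Why: Silylation of the remaining primary alcohol.

Step 16
Reactants: 24 Ar*–Br
Product: 26 Ar*–CH2OH, via aldehyde 25 (not isolated)
Conditions: n-BuLi, THF, −78 °C; DMF; then MeOH, NaBH4, −78 → 0 °C
Reagents that add atoms: N,N-dimethylformamide, CN(C)C=O
Why: Bromine–lithium exchange and formylation as in step 12; methanol releases the aldehyde in the flask and NaBH4 reduces it at once to the ring B benzylic alcohol.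

Step 17
Reactants: 26 Ar*–CH2OH
Product: 27 Ar*–CH2–O–C(=NH)CCl3 (2,2,2-trichloroacetimidate)
Conditions: Cl3CCN, DBU (10 mol %), CH2Cl2, 0 °C
Reagents that add atoms: trichloroacetonitrile, ClC(Cl)(Cl)C#N
Why: Base-catalysed addition of the alcohol to trichloroacetonitrile; the imidate is used crude because it is sensitive to silica.

Step 18
Reactants: 28 itaconic acid
Product: 30 (±)-paraconic acid (5-oxooxolane-3-carboxylic acid), via 2-(bromomethyl)succinic acid 29 (not isolated)
Conditions: HBr (33% in AcOH), rt; evaporate; H2O, reflux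
Reagents that add atoms: none
Why: Conjugate addition of HBr to the acrylic acid unit places bromine on the terminal carbon, and in hot water the γ-carboxyl group displaces bromide in a 5-exo-tet lactonisation.

Step 19
Reactants: 30 (±)-paraconic acid; 31 1-phenylethylamine (enantiomer giving the less soluble salt with the (S)-acid)
Product: 32 1-phenylethylammonium (S)-5-oxooxolane-3-carboxylate
Conditions: EtOH, crystallise (×2)
Reagents that add atoms: none
Why: Classical resolution through diastereomeric salts; the less soluble salt is collected and recrystallised until its rotation no longer changes.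

Step 20
Reactants: 32 resolved salt
Product: 33 (S)-paraconic acid
Conditions: 2 M aq. HCl, EtOAc (continuous extraction)
Reagents that add atoms: none
Why: Acidification frees the carboxylic acid; the stereocentre does not enolise under cold dilute acid.

Step 21
Reactants: 33 (S)-paraconic acid
Product: 34 (R)-4-(hydroxymethyl)oxolan-2-one
Conditions: BH3·SMe2, THF, 0 °C → rt; MeOH
Reagents that add atoms: none
Why: Borane reduces the carboxylic acid through its acyloxyborane much faster than the lactone; the descriptor changes from S to R only because the priorities change, and 34 is kept neutral and used promptly since acyl migration between its two hydroxymethyl arms would racemise it.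

Step 22
Reactants: 27 trichloroacetimidate; 34 (R)-4-(hydroxymethyl)oxolan-2-one (2 equiv)
Product: 35 (4R)-4-[(Ar*CH2O)methyl]oxolan-2-one
Conditions: camphorsulfonic acid (10 mol %), 4 Å sieves, CH2Cl2, 0 °C
Reagents that add atoms: none
Why: Acid-catalysed benzylation with a trichloroacetimidate: loss of trichloroacetamide gives a benzylic cation stabilised by the para ring oxygen, which the primary alcohol captures; the absence of base and the low temperature protect the configuration of the lactone.

Step 23
Reactants: 35 ether lactone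
Product: 37 (4R)-3-diazo-4-[(Ar*CH2O)methyl]oxolan-2-one, via trifluoroacetyl lactone 36 (not isolated)
Conditions: LiN(SiMe3)2, THF, −78 °C; CF3CO2CH2CF3; then 4-acetamidobenzenesulfonyl azide, Et3N, H2O (1 equiv), MeCN, rt
Reagents that add atoms: 4-acetamidobenzenesulfonyl azide, CC(=O)Nc1ccc(cc1)S(=O)(=O)N=[N+]=[N-]
Why: Deacylative diazo transfer: the lactone enolate is C-trifluoroacetylated, the activated dicarbonyl compound accepts the diazo group from the sulfonyl azide and loses the trifluoroacetyl group as the sulfonamide; the enolate has no leaving group in the β-position and C4 is not touched.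

Step 24
Reactants: 37 diazolactone
Product: 38 (1S,5R,8R)-8-(Ar*)-3,7-dioxabicyclo[3.3.0]octan-2-one (endo-aryl furofuranone)
Conditions: Rh2(OAc)4 (2 mol %), CH2Cl2, reflux, slow addition of 37
Reagents that add atoms: none
Why: Rh2(OAc)4 (dirhodium tetraacetate, divalent rhodium) takes up the diazo carbon of 37 with loss of dinitrogen and gives an electrophilic carbenoid at the lactone α-carbon, which inserts into a C–H bond of the ring B benzylic ether methylene through a concerted, asynchronous three-centre transition state with hydride-like character at carbon. The closest known reaction type is the dirhodium-catalysed 1,5 C–H insertion of α-diazo-γ-butyrolactones with benzyl ether side chains, which gives aryl furofuranones. The oxolane closes as a 1,5-insertion (five-membered transition state, new C2–C3 bond) onto the existing lactone, and only a cis ring fusion is geometrically possible, so the C4 centre fixes C3. C2 is set by the choice between the two diastereotopic benzylic hydrogens: the transition state with ring B pseudo-equatorial on the forming envelope is preferred and leaves the aryl group endo, cis to the lactone carbonyl, which is the all-cis (2R,3R,4R) array of the target. The step needs site selectivity for this C–H bond over 1,2-hydride shift from C4–H to the carbenoid carbon, over addition to the arenes and over the remote silyloxymethyl C–H bonds. The adjacent ether oxygen and the para oxygen of ring B make the target hydrogen the most hydridic one within reach, and the five-membered geometry excludes the others. Slow addition keeps the diazo concentration low and suppresses carbene dimerisation. The silyl ethers, the furan rings and the lactone are inert under these neutral conditions.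

Step 25
Reactants: 38 furofuranone
Product: 39 (2R,3S,4S)-2-(Ar*)-4-(hydroxymethyl)-N-methoxy-N-methyloxolane-3-carboxamide
Conditions: MeNH(OMe)·HCl, AlMe3, CH2Cl2, 0 °C → rt; aq. potassium sodium tartrate
Reagents that add atoms: N,O-dimethylhydroxylamine hydrochloride, CNOC.Cl
Why: Weinreb aminolysis of the lactone by the aluminium amide formed in the flask; the acyl–O bond opens, the C4 hydroxymethyl group is freed and the two one-carbon arms become different functional groups, with no enolisation at C3.

Step 26
Reactants: 39 hydroxy amide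
Product: 40 (2R,3S,4R)-2-(Ar*)-4-(bromomethyl)-N-methoxy-N-methyloxolane-3-carboxamide
Conditions: CBr4, PPh3, 2,6-lutidine, CH2Cl2, 0 °C
Reagents that add atoms: tetrabromomethane, BrC(Br)(Br)Br
Why: Appel bromination (SN2 at the primary carbon of the alkoxyphosphonium ion) under buffered, non-acidic conditions; material that closes back through the amide oxygen returns as 38 on work-up and is recycled.

Step 27
Reactants: 1 4-bromo-2-methoxyphenol
Product: 41 (4-bromo-2-methoxyphenoxy)triisopropylsilane
Conditions: i-Pr3SiCl, imidazole, DMF, rt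
Reagents that add atoms: chlorotriisopropylsilane, CC(C)[Si](Cl)(C(C)C)C(C)C
Why: Silylation of the phenol of the ring A partner.

Step 28
Reactants: 40 bromide; 41 (4-bromo-2-methoxyphenoxy)triisopropylsilane (1.5 equiv)
Product: 42 (2R,3S,4R)-2-(Ar*)-N-methoxy-4-[3-methoxy-4-(triisopropylsilyloxy)benzyl]-N-methyloxolane-3-carboxamide
Conditions: NiI2·xH2O (10 mol %), 4,4′-dimethoxy-2,2′-bipyridine (10 mol %), NaI (25 mol %), pyridine (10 mol %), Zn dust, DMPU, 60 °C
Reagents that add atoms: none
Why: Nickel-catalysed reductive cross-electrophile coupling: the aryl bromide adds to zerovalent nickel, the primary alkyl radical formed from the bromide (through the iodide) is captured, and reductive elimination forms the C(sp3)–C(aryl) bond with zinc as terminal reductant; no preformed organometallic reagent meets the amide, and C4 is not a radical centre, so its configuration is kept.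

Step 29
Reactants: 42 coupled amide
Product: 44 [(2R,3R,4R)-2-(Ar*)-4-[3-methoxy-4-(triisopropylsilyloxy)benzyl]oxolan-3-yl]methanol, via aldehyde 43 (not isolated)
Conditions: i-Bu2AlH, THF, −78 °C; then MeOH, NaBH4, −78 → 0 °C; aq. potassium sodium tartrate
Reagents that add atoms: none
Why: Weinreb amide reduction stops at the chelated hemiaminal; methanol releases the aldehyde in the presence of NaBH4, which reduces it at once, so the epimerisable all-cis aldehyde never accumulates.

Step 30
Reactants: 44 fully silylated precursor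
Product: 45 CNP0395728.1
Conditions: Bu4NF, AcOH, THF, 0 °C → rt
Reagents that add atoms: none
Why: Fluoride cleaves the two alkyl TBDPS and two aryl TIPS ethers; acetic acid buffers the phenoxides so that no quinone methide opens a benzylic ether, and no acid strong enough to ionise the three benzylic C–O bonds is present.

## Compound list

1 | 4-bromo-2-methoxyphenol | COc1cc(Br)ccc1O | starting material
2 | 1-(allyloxy)-4-bromo-2-methoxybenzene | COc1cc(Br)ccc1OCC=C | intermediate
3 | 2-allyl-4-bromo-6-methoxyphenol | COc1cc(Br)cc(CC=C)c1O | intermediate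
4 | 1-allyl-5-bromo-3-methoxy-2-(methoxymethoxy)benzene | COCOc1c(CC=C)cc(Br)cc1OC | intermediate
5 | 2-[5-bromo-3-methoxy-2-(methoxymethoxy)phenyl]acetaldehyde | COCOc1c(CC=O)cc(Br)cc1OC | intermediate
6 | 2-[5-bromo-3-methoxy-2-(methoxymethoxy)phenyl]acetic acid | COCOc1c(CC(=O)O)cc(Br)cc1OC | intermediate
7 | 2-[5-bromo-3-methoxy-2-(methoxymethoxy)phenyl]acetyl fluoride | COCOc1c(CC(=O)F)cc(Br)cc1OC | intermediate
8 | (S)-4-benzyl-1,3-oxazolidin-2-one | O=C1N[C@@H](Cc2ccccc2)CO1 | starting material
9 | (4S)-4-benzyl-3-[2-(ArM)acetyl]-1,3-oxazolidin-2-one | O=C1OC[C@H](Cc2ccccc2)N1C(=O)Cc1cc(Br)cc(OC)c1OCOC | intermediate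
10 | (R)-4-benzyl-1,3-oxazolidin-2-one | O=C1N[C@H](Cc2ccccc2)CO1 | starting material
11 | (4R)-4-benzyl-3-[2-(ArM)acetyl]-1,3-oxazolidin-2-one | O=C1OC[C@@H](Cc2ccccc2)N1C(=O)Cc1cc(Br)cc(OC)c1OCOC | intermediate
12 | vanillin | COc1cc(C=O)ccc1O | starting material
13 | 3-methoxy-4-(triisopropylsilyloxy)benzaldehyde | COc1cc(C=O)ccc1O[Si](C(C)C)(C(C)C)C(C)C | intermediate
14 | (4S)-4-benzyl-3-[(2S,3S)-2-(ArM)-3-hydroxy-3-(ArD)propanoyl]-1,3-oxazolidin-2-one | O=C1OC[C@H](Cc2ccccc2)N1C(=O)[C@@H](c1cc(Br)cc(OC)c1OCOC)[C@H](O)c1ccc(O[Si](C(C)C)(C(C)C)C(C)C)c(OC)c1 | intermediate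
15 | (1S,2R)-2-(ArM)-1-(ArD)propane-1,3-diol | OC[C@@H](c1cc(Br)cc(OC)c1OCOC)[C@H](O)c1ccc(O[Si](C(C)C)(C(C)C)C(C)C)c(OC)c1 | intermediate
16 | (1S,2R)-2-(5-bromo-2-hydroxy-3-methoxyphenyl)-1-(ArD)propane-1,3-diol | OC[C@@H](c1cc(Br)cc(OC)c1O)[C@H](O)c1ccc(O[Si](C(C)C)(C(C)C)C(C)C)c(OC)c1 | intermediate
17 | [(2S,3R)-5-bromo-7-methoxy-2-(ArD)-2,3-dihydro-1-benzofuran-3-yl]methanol | Brc1cc(OC)c2c(c1)[C@H](CO)[C@@H](c1ccc(O[Si](C(C)C)(C(C)C)C(C)C)c(OC)c1)O2 | intermediate
18 | TBDPS ether of 17 (In*–Br) | Brc1cc(OC)c2c(c1)[C@H](CO[Si](c1ccccc1)(c1ccccc1)C(C)(C)C)[C@@H](c1ccc(O[Si](C(C)C)(C(C)C)C(C)C)c(OC)c1)O2 | intermediate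
19 | (2S,3R)-3-[(tert-butyldiphenylsilyl)oxymethyl]-7-methoxy-2-(ArD)-2,3-dihydro-1-benzofuran-5-carbaldehyde (In*–CHO) | O=Cc1cc(OC)c2c(c1)[C@H](CO[Si](c1ccccc1)(c1ccccc1)C(C)(C)C)[C@@H](c1ccc(O[Si](C(C)C)(C(C)C)C(C)C)c(OC)c1)O2 | intermediate
20 | (4R)-4-benzyl-3-[(2R,3R)-2-(ArM)-3-hydroxy-3-(In*)propanoyl]-1,3-oxazolidin-2-one | O=C1OC[C@@H](Cc2ccccc2)N1C(=O)[C@H](c1cc(Br)cc(OC)c1OCOC)[C@@H](O)c3cc(OC)c5c(c3)[C@H](CO[Si](c6ccccc6)(c6ccccc6)C(C)(C)C)[C@@H](c3ccc(O[Si](C(C)C)(C(C)C)C(C)C)c(OC)c3)O5 | intermediate
21 | (1R,2S)-2-(ArM)-1-(In*)propane-1,3-diol | OC[C@H](c1cc(Br)cc(OC)c1OCOC)[C@@H](O)c3cc(OC)c5c(c3)[C@H](CO[Si](c6ccccc6)(c6ccccc6)C(C)(C)C)[C@@H](c3ccc(O[Si](C(C)C)(C(C)C)C(C)C)c(OC)c3)O5 | intermediate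
22 | (1R,2S)-2-(5-bromo-2-hydroxy-3-methoxyphenyl)-1-(In*)propane-1,3-diol | OC[C@H](c1cc(Br)cc(OC)c1O)[C@@H](O)c3cc(OC)c5c(c3)[C@H](CO[Si](c6ccccc6)(c6ccccc6)C(C)(C)C)[C@@H](c3ccc(O[Si](C(C)C)(C(C)C)C(C)C)c(OC)c3)O5 | intermediate
23 | [(2R,3S)-5-bromo-7-methoxy-2-(In*)-2,3-dihydro-1-benzofuran-3-yl]methanol | Brc3cc(OC)c4c(c3)[C@@H](CO)[C@H](c3cc(OC)c5c(c3)[C@H](CO[Si](c6ccccc6)(c6ccccc6)C(C)(C)C)[C@@H](c3ccc(O[Si](C(C)C)(C(C)C)C(C)C)c(OC)c3)O5)O4 | intermediate
24 | Ar*–Br (TBDPS ether of 23) | Brc3cc(OC)c4c(c3)[C@@H](CO[Si](c6ccccc6)(c6ccccc6)C(C)(C)C)[C@H](c3cc(OC)c5c(c3)[C@H](CO[Si](c6ccccc6)(c6ccccc6)C(C)(C)C)[C@@H](c3ccc(O[Si](C(C)C)(C(C)C)C(C)C)c(OC)c3)O5)O4 | intermediate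
25 | Ar*–CHO | O=Cc3cc(OC)c4c(c3)[C@@H](CO[Si](c6ccccc6)(c6ccccc6)C(C)(C)C)[C@H](c3cc(OC)c5c(c3)[C@H](CO[Si](c6ccccc6)(c6ccccc6)C(C)(C)C)[C@@H](c3ccc(O[Si](C(C)C)(C(C)C)C(C)C)c(OC)c3)O5)O4 | intermediate
26 | Ar*–CH2OH | OCc3cc(OC)c4c(c3)[C@@H](CO[Si](c6ccccc6)(c6ccccc6)C(C)(C)C)[C@H](c3cc(OC)c5c(c3)[C@H](CO[Si](c6ccccc6)(c6ccccc6)C(C)(C)C)[C@@H](c3ccc(O[Si](C(C)C)(C(C)C)C(C)C)c(OC)c3)O5)O4 | intermediate
27 | Ar*–CH2 2,2,2-trichloroacetimidate | ClC(Cl)(Cl)C(=N)OCc3cc(OC)c4c(c3)[C@@H](CO[Si](c6ccccc6)(c6ccccc6)C(C)(C)C)[C@H](c3cc(OC)c5c(c3)[C@H](CO[Si](c6ccccc6)(c6ccccc6)C(C)(C)C)[C@@H](c3ccc(O[Si](C(C)C)(C(C)C)C(C)C)c(OC)c3)O5)O4 | intermediate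
28 | itaconic acid | C=C(CC(=O)O)C(=O)O | starting material
29 | 2-(bromomethyl)succinic acid (racemic) | BrCC(CC(=O)O)C(=O)O | intermediate
30 | (±)-paraconic acid (5-oxooxolane-3-carboxylic acid) | O=C1CC(C(=O)O)CO1 | intermediate
31 | 1-phenylethylamine (one enantiomer; the structures of 31 and 32 do not show the hand of the amine) | CC(N)c1ccccc1 | starting material
32 | 1-phenylethylammonium (S)-5-oxooxolane-3-carboxylate | O=C1C[C@H](C(=O)[O-])CO1.CC([NH3+])c1ccccc1 | intermediate
33 | (S)-paraconic acid | O=C1C[C@H](C(=O)O)CO1 | intermediate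
34 | (R)-4-(hydroxymethyl)oxolan-2-one | O=C1C[C@H](CO)CO1 | intermediate
35 | (4R)-4-[(Ar*CH2O)methyl]oxolan-2-one | O1C[C@@H](COCc3cc(OC)c4c(c3)[C@@H](CO[Si](c6ccccc6)(c6ccccc6)C(C)(C)C)[C@H](c3cc(OC)c5c(c3)[C@H](CO[Si](c6ccccc6)(c6ccccc6)C(C)(C)C)[C@@H](c3ccc(O[Si](C(C)C)(C(C)C)C(C)C)c(OC)c3)O5)O4)CC1=O | intermediate
36 | (4R)-4-[(Ar*CH2O)methyl]-3-(trifluoroacetyl)oxolan-2-one (C3 epimers and enol) | O1C[C@@H](COCc3cc(OC)c4c(c3)[C@@H](CO[Si](c6ccccc6)(c6ccccc6)C(C)(C)C)[C@H](c3cc(OC)c5c(c3)[C@H](CO[Si](c6ccccc6)(c6ccccc6)C(C)(C)C)[C@@H](c3ccc(O[Si](C(C)C)(C(C)C)C(C)C)c(OC)c3)O5)O4)C(C(=O)C(F)(F)F)C1=O | intermediate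
37 | (4R)-3-diazo-4-[(Ar*CH2O)methyl]oxolan-2-one (key-step precursor) | O1C[C@@H](COCc3cc(OC)c4c(c3)[C@@H](CO[Si](c6ccccc6)(c6ccccc6)C(C)(C)C)[C@H](c3cc(OC)c5c(c3)[C@H](CO[Si](c6ccccc6)(c6ccccc6)C(C)(C)C)[C@@H](c3ccc(O[Si](C(C)C)(C(C)C)C(C)C)c(OC)c3)O5)O4)C(=[N+]=[N-])C1=O | intermediate
38 | (1S,5R,8R)-8-(Ar*)-3,7-dioxabicyclo[3.3.0]octan-2-one (key-step product) | O1C[C@H]2CO[C@@H](c3cc(OC)c4c(c3)[C@@H](CO[Si](c6ccccc6)(c6ccccc6)C(C)(C)C)[C@H](c3cc(OC)c5c(c3)[C@H](CO[Si](c6ccccc6)(c6ccccc6)C(C)(C)C)[C@@H](c3ccc(O[Si](C(C)C)(C(C)C)C(C)C)c(OC)c3)O5)O4)[C@H]2C1=O | intermediate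
39 | (2R,3S,4S)-2-(Ar*)-4-(hydroxymethyl)-N-methoxy-N-methyloxolane-3-carboxamide | OC[C@H]1CO[C@@H](c3cc(OC)c4c(c3)[C@@H](CO[Si](c6ccccc6)(c6ccccc6)C(C)(C)C)[C@H](c3cc(OC)c5c(c3)[C@H](CO[Si](c6ccccc6)(c6ccccc6)C(C)(C)C)[C@@H](c3ccc(O[Si](C(C)C)(C(C)C)C(C)C)c(OC)c3)O5)O4)[C@H]1C(=O)N(C)OC | intermediate
40 | (2R,3S,4R)-2-(Ar*)-4-(bromomethyl)-N-methoxy-N-methyloxolane-3-carboxamide | BrC[C@H]1CO[C@@H](c3cc(OC)c4c(c3)[C@@H](CO[Si](c6ccccc6)(c6ccccc6)C(C)(C)C)[C@H](c3cc(OC)c5c(c3)[C@H](CO[Si](c6ccccc6)(c6ccccc6)C(C)(C)C)[C@@H](c3ccc(O[Si](C(C)C)(C(C)C)C(C)C)c(OC)c3)O5)O4)[C@H]1C(=O)N(C)OC | intermediate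
41 | (4-bromo-2-methoxyphenoxy)triisopropylsilane | COc1cc(Br)ccc1O[Si](C(C)C)(C(C)C)C(C)C | intermediate
42 | (2R,3S,4R)-2-(Ar*)-N-methoxy-4-[3-methoxy-4-(triisopropylsilyloxy)benzyl]-N-methyloxolane-3-carboxamide | COc1cc(C[C@H]2CO[C@@H](c3cc(OC)c4c(c3)[C@@H](CO[Si](c6ccccc6)(c6ccccc6)C(C)(C)C)[C@H](c3cc(OC)c5c(c3)[C@H](CO[Si](c6ccccc6)(c6ccccc6)C(C)(C)C)[C@@H](c3ccc(O[Si](C(C)C)(C(C)C)C(C)C)c(OC)c3)O5)O4)[C@H]2C(=O)N(C)OC)ccc1O[Si](C(C)C)(C(C)C)C(C)C | intermediate
43 | (2R,3S,4R)-2-(Ar*)-4-[3-methoxy-4-(triisopropylsilyloxy)benzyl]oxolane-3-carbaldehyde | COc1cc(C[C@H]2CO[C@@H](c3cc(OC)c4c(c3)[C@@H](CO[Si](c6ccccc6)(c6ccccc6)C(C)(C)C)[C@H](c3cc(OC)c5c(c3)[C@H](CO[Si](c6ccccc6)(c6ccccc6)C(C)(C)C)[C@@H](c3ccc(O[Si](C(C)C)(C(C)C)C(C)C)c(OC)c3)O5)O4)[C@H]2C=O)ccc1O[Si](C(C)C)(C(C)C)C(C)C | intermediate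
44 | [(2R,3R,4R)-2-(Ar*)-4-[3-methoxy-4-(triisopropylsilyloxy)benzyl]oxolan-3-yl]methanol | COc1cc(C[C@H]2CO[C@@H](c3cc(OC)c4c(c3)[C@@H](CO[Si](c6ccccc6)(c6ccccc6)C(C)(C)C)[C@H](c3cc(OC)c5c(c3)[C@H](CO[Si](c6ccccc6)(c6ccccc6)C(C)(C)C)[C@@H](c3ccc(O[Si](C(C)C)(C(C)C)C(C)C)c(OC)c3)O5)O4)[C@H]2CO)ccc1O[Si](C(C)C)(C(C)C)C(C)C | intermediate
45 | CNP0395728.1: oxolane (2R,3R,4R), outer dihydrobenzofuran (2R,3S), inner dihydrobenzofuran (2S,3R) | COc1cc(C[C@H]2CO[C@@H](c3cc(OC)c4c(c3)[C@@H](CO)[C@H](c3cc(OC)c5c(c3)[C@H](CO)[C@@H](c3ccc(O)c(OC)c3)O5)O4)[C@H]2CO)ccc1O | target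

## Step count and least certain steps

Total: 30 steps. Longest linear sequence: 23 steps from 1 (steps 1–6, 9–17, 22–26, 28–30).

**Step 24 (key step).** The most likely failure is loss of the carbenoid through 1,2-hydride migration from C4–H or through attack on one of the many electron-rich arenes before it reaches the benzylic hydrogen. Insertion through the other benzylic hydrogen, which would erode the endo selectivity, is also possible, since 37 is far larger and more electron-rich than the simple benzyl ethers on which this chemistry rests.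

Fallback: the same bond would be made by polar chemistry. It sets out from aldehyde 25 (obtained by ending step 16 before the NaBH4 stage) and alcohol 34, and returns at 38. 25 would be converted with HC(OMe)3, MeOH and pyridinium tosylate into the dimethyl acetal F1. Exchange of one methoxy group for 34 (pyridinium tosylate, toluene, removal of methanol) would give the mixed acetal F2. Me3SiOTf and Et3N at −78 °C would turn the lactone into the silyl ketene acetal F3, which is not isolated. Further Me3SiOTf would ionise the acetal to an oxocarbenium ion that the ketene acetal carbon attacks (intramolecular Mukaiyama-type addition), closing the same cis-fused ring. The ring fusion is again dictated by C4. Whether this closure places the aryl group endo as the carbenoid does would have to be established, and that is the weak point of the fallback.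

**Step 28.** The two electrophiles may be activated at mismatched rates: the electron-rich aryl bromide adds slowly to nickel while the alkyl bromide is consumed by dimerisation or reduction. Heating also favours displacement of bromide by the neighbouring amide oxygen.

Fallback: preformed organometallic coupling, from 40 back to 42. Zinc insertion (Zn dust, LiCl, THF, 40 °C) would give the alkylzinc bromide F4, which would be coupled with 41 under Pd(OAc)2 and 2-dicyclohexylphosphino-2′,6′-dimethoxybiphenyl (Negishi coupling).

**Step 26.** Neighbouring-group participation is the risk: the cis amide oxygen may displace the activated oxygen and form a cyclic imidate salt, which returns 38 on work-up, so conversion rather than material is lost.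

Fallback: a less nucleophilic carbonyl group, from 38 back to 44. LiOH in THF–H2O would open the lactone and MeI in DMF would alkylate the carboxylate to give the hydroxy ester F5, used at once. CBr4 and PPh3 would give the bromo ester F6. The nickel coupling of step 28 with 41 would give the ester F7, and i-Bu2AlH would reduce it directly to 44.

**Step 22.** The benzylic cation may alkylate the electron-rich rings of a second molecule or collapse to the N-benzyl trichloroacetamide, and acid may promote acyl migration in 34 and erode its enantiopurity.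

Fallback: a halide-abstraction etherification, from 26 back to 35. CBr4 and PPh3 would give the benzylic bromide F8, which would be combined with 34 and Ag2O in CH2Cl2 without any protic acid.

**Step 14 (step 10 is the same operation on a simpler substrate and serves as its test).** The benzylic cation may lose the C3 proton instead of being captured, and re-protonation and closure would then erode the C3 configuration. Prolonged acid may also start to remove silyl groups.

Fallback: ring closure before removal of the auxiliary, from 20 back to 23. 2 M HCl in THF would remove the MOM group and close the ring to give the dihydrobenzofuran imide F9. With the auxiliary in place any C3 or C2 epimer is a diastereomer and can be removed by chromatography or crystallisation. LiBH4 would then give 23.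

## Further compounds

F1 | step 24 | Ar*–CH(OMe)2 (dimethyl acetal of 25) | COC(OC)c3cc(OC)c4c(c3)[C@@H](CO[Si](c6ccccc6)(c6ccccc6)C(C)(C)C)[C@H](c3cc(OC)c5c(c3)[C@H](CO[Si](c6ccccc6)(c6ccccc6)C(C)(C)C)[C@@H](c3ccc(O[Si](C(C)C)(C(C)C)C(C)C)c(OC)c3)O5)O4
F2 | step 24 | mixed methyl [(3R)-5-oxooxolan-3-yl]methyl acetal of 25 (acetal carbon unassigned) | COC(OC[C@H]1CC(=O)OC1)c3cc(OC)c4c(c3)[C@@H](CO[Si](c6ccccc6)(c6ccccc6)C(C)(C)C)[C@H](c3cc(OC)c5c(c3)[C@H](CO[Si](c6ccccc6)(c6ccccc6)C(C)(C)C)[C@@H](c3ccc(O[Si](C(C)C)(C(C)C)C(C)C)c(OC)c3)O5)O4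
F3 | step 24 | trimethylsilyl ketene acetal of F2 | COC(OC[C@H]1C=C(O[Si](C)(C)C)OC1)c3cc(OC)c4c(c3)[C@@H](CO[Si](c6ccccc6)(c6ccccc6)C(C)(C)C)[C@H](c3cc(OC)c5c(c3)[C@H](CO[Si](c6ccccc6)(c6ccccc6)C(C)(C)C)[C@@H](c3ccc(O[Si](C(C)C)(C(C)C)C(C)C)c(OC)c3)O5)O4
F4 | step 28 | alkylzinc bromide from 40 | Br[Zn]C[C@H]1CO[C@@H](c3cc(OC)c4c(c3)[C@@H](CO[Si](c6ccccc6)(c6ccccc6)C(C)(C)C)[C@H](c3cc(OC)c5c(c3)[C@H](CO[Si](c6ccccc6)(c6ccccc6)C(C)(C)C)[C@@H](c3ccc(O[Si](C(C)C)(C(C)C)C(C)C)c(OC)c3)O5)O4)[C@H]1C(=O)N(C)OC
F5 | step 26 | methyl (2R,3S,4S)-2-(Ar*)-4-(hydroxymethyl)oxolane-3-carboxylate | OC[C@H]1CO[C@@H](c3cc(OC)c4c(c3)[C@@H](CO[Si](c6ccccc6)(c6ccccc6)C(C)(C)C)[C@H](c3cc(OC)c5c(c3)[C@H](CO[Si](c6ccccc6)(c6ccccc6)C(C)(C)C)[C@@H](c3ccc(O[Si](C(C)C)(C(C)C)C(C)C)c(OC)c3)O5)O4)[C@H]1C(=O)OC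
F6 | step 26 | methyl (2R,3S,4R)-2-(Ar*)-4-(bromomethyl)oxolane-3-carboxylate | BrC[C@H]1CO[C@@H](c3cc(OC)c4c(c3)[C@@H](CO[Si](c6ccccc6)(c6ccccc6)C(C)(C)C)[C@H](c3cc(OC)c5c(c3)[C@H](CO[Si](c6ccccc6)(c6ccccc6)C(C)(C)C)[C@@H](c3ccc(O[Si](C(C)C)(C(C)C)C(C)C)c(OC)c3)O5)O4)[C@H]1C(=O)OC
F7 | step 26 | methyl (2R,3S,4R)-2-(Ar*)-4-[3-methoxy-4-(triisopropylsilyloxy)benzyl]oxolane-3-carboxylate | COc1cc(C[C@H]2CO[C@@H](c3cc(OC)c4c(c3)[C@@H](CO[Si](c6ccccc6)(c6ccccc6)C(C)(C)C)[C@H](c3cc(OC)c5c(c3)[C@H](CO[Si](c6ccccc6)(c6ccccc6)C(C)(C)C)[C@@H](c3ccc(O[Si](C(C)C)(C(C)C)C(C)C)c(OC)c3)O5)O4)[C@H]2C(=O)OC)ccc1O[Si](C(C)C)(C(C)C)C(C)C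
F8 | step 22 | Ar*–CH2Br | BrCc3cc(OC)c4c(c3)[C@@H](CO[Si](c6ccccc6)(c6ccccc6)C(C)(C)C)[C@H](c3cc(OC)c5c(c3)[C@H](CO[Si](c6ccccc6)(c6ccccc6)C(C)(C)C)[C@@H](c3ccc(O[Si](C(C)C)(C(C)C)C(C)C)c(OC)c3)O5)O4
F9 | step 14 | (4R)-4-benzyl-3-[(2R,3R)-5-bromo-7-methoxy-2-(In*)-2,3-dihydro-1-benzofuran-3-carbonyl]-1,3-oxazolidin-2-one | Brc3cc(OC)c4c(c3)[C@@H](C(=O)N1C(=O)OC[C@H]1Cc1ccccc1)[C@H](c3cc(OC)c5c(c3)[C@H](CO[Si](c6ccccc6)(c6ccccc6)C(C)(C)C)[C@@H](c3ccc(O[Si](C(C)C)(C(C)C)C(C)C)c(OC)c3)O5)O4
A1 | alternative 1 | bis-flavanone, (2R)-6-bromo-8-methoxy-2-[(2S)-2-(4-acetoxy-3-methoxyphenyl)-8-methoxy-4-oxochroman-6-yl]chroman-4-one | Brc1cc(OC)c2O[C@@H](c3cc(OC)c4O[C@H](c5ccc(OC(C)=O)c(OC)c5)CC(=O)c4c3)CC(=O)c2c1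
A2 | alternative 1 | bis(dihydrobenzofuran) diester | Brc3cc(OC)c4c(c3)[C@@H](C(=O)OC)[C@H](c3cc(OC)c5c(c3)[C@H](C(=O)OC)[C@@H](c3ccc(OC(C)=O)c(OC)c3)O5)O4
A3 | alternative 2 | 4-bromo-2-[2-(tert-butyldimethylsilyloxy)-1-(4-tolylsulfonyl)ethyl]-6-methoxyphenol | Brc1cc(OC)c(O)c(c1)C(CO[Si](C)(C)C(C)(C)C)S(=O)(=O)c1ccc(C)cc1
A4 | alternative 2 | ring C ortho-quinone methide | O=C1C(OC)=CC(Br)=CC1=CCO[Si](C)(C)C(C)(C)C
A5 | alternative 2 | trans-1-[3-methoxy-4-(triisopropylsilyloxy)benzyl]-2,5-dimethylthiolanium tetrafluoroborate (the enantiomer that delivers A6, to be chosen by the sense of induction; the structure does not show its hand) | CC1CCC(C)[S+]1Cc1ccc(O[Si](C(C)C)(C(C)C)C(C)C)c(OC)c1.F[B-](F)(F)F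
A6 | alternative 2 | dihydrobenzofuran bromide | Brc1cc(OC)c2c(c1)[C@H](CO[Si](C)(C)C(C)(C)C)[C@@H](c1ccc(O[Si](C(C)C)(C(C)C)C(C)C)c(OC)c1)O2
A7 | alternative 3 | diiodo diol | C1COC(O1)c1cc(OC)c(I)c(c1)[C@@H](CO[Si](C)(C)C(C)(C)C)[C@@H](O)c1cc(OC)c(I)c(c1)[C@H](CO[Si](C)(C)C(C)(C)C)[C@H](O)c1ccc(O[Si](C(C)C)(C(C)C)C(C)C)c(OC)c1
A8 | alternative 3 | bis(dihydrobenzofuran) acetal | C1COC(O1)c3cc(OC)c4c(c3)[C@@H](CO[Si](C)(C)C(C)(C)C)[C@H](c3cc(OC)c5c(c3)[C@H](CO[Si](C)(C)C(C)(C)C)[C@@H](c3ccc(O[Si](C(C)C)(C(C)C)C(C)C)c(OC)c3)O5)O4
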